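## The problem

1. Target 22 is a (2S)-5,7-dihydroxyflavanone. Its ring A (C4a, C5, C6, C7, C8, C8a) is hexasubstituted: three oxygens (O1, 5-OH, 7-OH) alternate with three different carbon substituents. These are the C4 acyl carbon at C4a, the three-ring benzyl chain (rings D, E, F) at C6, and a 2-hydroxybenzyl group (ring C) at C8.
2. C6 and C8 each sit between two oxygens and are electronically almost alike. O1 and 5-OH are likewise equivalent ortho partners of the C4 carbonyl. Any route that decorates a purchased phloroglucinol core must therefore make two regiochemical choices with nothing in the substrate to decide them.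
3. The only stereocentre, C2, lies β to C4=O and carries O1 as a leaving group. Acid, base or heat open O1–C2 to the chalcone. This racemises C2 and, once 5-OH is free, allows re-closure on either oxygen, which exchanges the C6 and C8 substituents (Wessely–Moser type). No other stereocentre is available to control C2.
4. The side chain has its own regiochemistry. Ring D is joined ortho (to ring A) and para (to ring E) to its hydroxyl. Ring E is joined at both ortho positions to two different partners, with its para position free. Ambident phenols do not deliver these patterns selectively.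
5. Six free phenols and four doubly benzylic methylenes rule out strong acid, base or oxidant once the flavanone exists.
6. The enabling feature is this: in ring A the carbon-substituted C6 lies between the oxygen-bearing C5 and C7, and C5 is bonded to C4a. If C6 is exchanged for an oxygen atom, ring A becomes the 2-pyrone ring (C5 lactone carbonyl, O6, C7) of a pyrano[4,3-b]pyran-4,5-dione. C6 and its benzyl arm then form the first carbon of a side chain on C7, and this compound is an isomer of the chromone.
7. A 4-hydroxy-2-pyrone has one hydroxyl (the future O1) and one nucleophilic carbon (the future C4a), so both regiochemical choices vanish. Ring B is a plain phenyl on C2, so the stereocentre can be left out until ring A is finished.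

## Retrosynthesis

**22 to 21.** The six O–benzyl bonds are cut last. A flavanone with free 5-OH tolerates neither base nor Lewis acid, so one kind of protecting group is used that falls under neutral hydrogenolysis. The forward step must leave C4=O and the benzylic C2–O1 bond alone.

**21 to 20.** The C2–phenyl bond (ring B) is cut. The alternatives are O1–C2 (chalcone closure, reversible) and C2–C3 (aldol). Precursor 20 is a flat, achiral chromone that cannot open to a chalcone, so neither C2 nor the C6/C8 assignment is at risk in anything done before this step. The forward reaction is a catalytic enantioselective 1,4-addition of a phenylboron reagent. The C6 and C8 arms lie far from C2.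

**20 to 19 to 17 (key).** After removal of two benzyl groups, the C5–C6 bond of ring A is cut and C5 is reconnected to the oxygen on C7. This gives the isomeric bis-pyrone 17. The neighbouring cuts (C6–CH2, C8–CH2) are Friedel–Crafts bonds with no regiocontrol. This cut removes the hexasubstituted benzene altogether and leaves a heterocycle whose substituent positions are set by enolate chemistry. The forward reaction is a base-induced ring opening and carbon re-closure that swaps O6 for C6.

**17 to 14.** C4a–C4 and O1–C2 are cut, which removes a three-carbon β-alkoxyacryloyl unit. Pyrone 14 has a single hydroxyl and a single nucleophilic CH, so the annulation has only one possible outcome. An acylphloroglucinol would offer two.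

**14 to 3 and 12 (via 13).** The lactone bond C5–O6 and the C7–C8 bond are cut. This is the convergent union. β-Keto ester 3 brings C5, C4a, C8a and C8 with the ring C arm. Ester 12 brings C7 and C6 with the D–E–F arm. The forward reaction is a γ-acylation of the dianion of 3 by 12, followed by enol lactonisation.

**3 to 1 and 2.** The C8–CH2 (ring C) bond is cut. On the arene this would be a Friedel–Crafts bond. Here it is the SN2 alkylation of the terminal carbanion of 1 by bromide 2.

**12 to 11 to 10 to 9 and 6; 9 to 7 and 8.** In ring E the C–OH is flanked by two CH2 bridges and faces three contiguous CH groups, which is the pattern of a cyclohexanone. Retro-isoaromatisation of 11 gives dienone 10. Two aldol cuts then lead to 7, 8 and 6. The ketone α-carbons encode the ortho,ortho′ pattern, and the para position is never touched.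

**6 to 5 to 4.** Ring D comes from lactone 4 together with its oxygen and the ortho three-carbon chain (bridge CH2, C6, C5). Only a formyl group para to the oxygen has to be added.

## Roads not taken

**Alternative 1 (the obvious one).**
- *Cut:* C6–CH2 and C8–CH2.
- *Forward key step:* Lewis-acid or thermal ortho-quinone methide hydroxybenzylation of (S)-pinocembrin A1, once with the parent ortho-hydroxybenzyl donor and once with the three-ring benzylic alcohol A2.
- *Why the chosen plan is better:*
  - The first benzylation must choose between C6 and C8. Nothing in A1 decides this, so the 8-isomer A3 and the 6-isomer A4 both arise and have to be separated.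
  - Each new hydroxybenzyl ring is itself a nucleophile, and A2 can condense with itself.
  - The conditions that generate the quinone methide also open O1–C2 of a 5-hydroxyflavanone, so configuration and the C6/C8 assignment are both exposed.
  - A2 would still need a regiodefined synthesis of its own.
  - The chosen plan makes both ring A–CH2 bonds on sp3 carbon before ring A exists, and keeps C2 sp2 until the end.

**Alternative 2.**
- *Cut:* O1–C2.
- *Forward key step:* catalytic enantioselective intramolecular oxa-Michael addition of the fully armed chalcone A5.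
- *Why the chosen plan is better:*
  - A5 has two ortho hydroxyls flanked by nearly identical benzyl arms, so it gives two constitutional isomers unless one hydroxyl is masked, and no reagent can tell them apart.
  - The closure is reversible, so selectivity can erode.
  - Efficient catalysts of this type usually need an extra activating ester that must be added and removed.
  - The chosen plan fixes O1 by connectivity and forms the stereocentre through an irreversible C–C bond.

**Alternative 3.**
- *Cut:* C6–CH2 on a purchased ring A, with the same endgame.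
- *Forward key step:* Negishi coupling of the 6-iodochromone A6 with the benzylic zinc chloride A7 to give 20.
- *Why the chosen plan is better:*
  - A6 depends on a purely steric discrimination between two chelated hydroxyls of a C-benzylated acylphloroglucinol to define O1.
  - The coupling takes place at an iodide flanked by two benzyloxy groups.
  - A7 needs a one-carbon handle on ring D that costs an ester reduction and a halogenation.
  - The step count is no lower, and two steps rest on selectivity rather than on connectivity.

Key step: step 10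

**Remarks.**
- Flavanone numbering is used for all atoms that end up in the flavanone. In 17 it coincides with the pyrano[4,3-b]pyran numbering, position 6 being oxygen.
- Ar(DEF) = 2-(benzyloxy)-5-{2-(benzyloxy)-3-[2-(benzyloxy)benzyl]benzyl}phenyl, that is, rings D, E and F as benzyl ethers.
- Assumption: the (S) antipode of the diphosphine in step 12 is taken to give the (2S) product. If the sense of induction is the opposite, the (R) ligand is used and nothing else changes.

## Steps

Step 1
Reactants: 1 methyl acetoacetate; 2 1-(benzyloxy)-2-(bromomethyl)benzene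
Product: 3 methyl 5-[2-(benzyloxy)phenyl]-3-oxopentanoate
Conditions: LiN(iPr)2 (2.1 equiv), THF, −78 to 0 °C; 2, 0 °C; aq. HCl
Reagents that add atoms: none
Why: γ-Alkylation of a β-keto ester dianion: the more basic terminal carbanion attacks the benzylic bromide, so the future C8–CH2 bond is made as an SN2 reaction with no regiochemical issue.

Step 2
Reactants: 4 3,4-dihydrocoumarin (chroman-2-one)
Product: 5 methyl 3-[2-(benzyloxy)phenyl]propanoate
Conditions: NaOMe (1.05 equiv), MeOH, rt; BnBr, 50 °C
Reagents that add atoms: sodium methoxide [Na+].[O-]C; benzyl bromide BrCc1ccccc1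
Why: Methoxide opens the aryl lactone to the phenoxide ester, which is trapped at once by Williamson etherification before it can re-lactonise.

Step 3
Reactants: 5 methyl 3-[2-(benzyloxy)phenyl]propanoate
Product: 6 methyl 3-[2-(benzyloxy)-5-formylphenyl]propanoate
Conditions: Cl2CHOMe, TiCl4, CH2Cl2, −40 to 0 °C; H2O
Reagents that add atoms: dichloromethyl methyl ether COC(Cl)Cl; water O
Why: Rieche formylation: the benzyloxy group directs to its para position, since one ortho site carries the chain and the other is more hindered, and this is the carbon that becomes the bridge to ring E. The low temperature should spare the benzyl ether.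

Step 4
Reactants: 7 cyclohexanone; 8 2-(benzyloxy)benzaldehyde
Product: 9 (E)-2-[2-(benzyloxy)benzylidene]cyclohexan-1-one
Conditions: 7 (4 equiv), NaOH (0.2 equiv), H2O/EtOH, rt
Reagents that add atoms: none
Why: Claisen–Schmidt condensation: the excess of ketone should hold the reaction at the mono-arylidene stage, and the E geometry is the thermodynamic one.

Step 5
Reactants: 9 (E)-2-[2-(benzyloxy)benzylidene]cyclohexan-1-one; 6 methyl 3-[2-(benzyloxy)-5-formylphenyl]propanoate
Product: 10 methyl 3-[2-(benzyloxy)-5-({(1E,3E)-3-[2-(benzyloxy)benzylidene]-2-oxocyclohexylidene}methyl)phenyl]propanoate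
Conditions: NaOMe (0.2 equiv), MeOH/THF, 3 Å sieves, rt
Reagents that add atoms: none
Why: Second Claisen–Schmidt condensation at the only remaining α′-methylene of 9 with a non-enolisable aldehyde. Methoxide in methanol makes ester exchange degenerate.

Step 6
Reactants: 10 the unsymmetrical 2,6-bis(arylidene)cyclohexanone
Product: 11 methyl 3-[2-(benzyloxy)-5-({3-[2-(benzyloxy)benzyl]-2-hydroxyphenyl}methyl)phenyl]propanoate
Conditions: RhCl3·3H2O (5 mol %), MeOH/toluene, 90 °C, sealed tube
Reagents that add atoms: none
Why: Known isoaromatisation of 2,6-dibenzylidenecyclohexanones to 2,6-dibenzylphenols: rhodium hydride addition and elimination move both exocyclic double bonds into the ring, and the dienone tautomerises. The ortho,ortho′ pattern of ring E follows from the ketone α-carbons.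

Step 7
Reactants: 11 the ring E phenol
Product: 12 methyl 3-Ar(DEF)-propanoate
Conditions: BnBr, K2CO3, DMF, 60 °C
Reagents that add atoms: benzyl bromide BrCc1ccccc1
Why: Williamson etherification of the hindered phenol, which removes the only acidic proton that would quench the dianion in step 8.

Step 8
Reactants: 3 methyl 5-[2-(benzyloxy)phenyl]-3-oxopentanoate; 12 methyl 3-Ar(DEF)-propanoate
Product: 14 5-[2-(benzyloxy)benzyl]-4-hydroxy-6-[2-Ar(DEF)-ethyl]-2H-pyran-2-one, via open-chain dioxo ester 13 (not isolated)
Conditions: 3 (2.5 equiv), LiN(iPr)2 (5.2 equiv), THF, −78 to 0 °C; 12; aq. HCl, 0 °C; DBU (0.2 equiv), toluene, 90 °C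
Reagents that add atoms: none
Why: Claisen acylation of a β-keto ester dianion at its γ-carbon by an ester, the standard entry to 3,5-dioxo esters, with excess dianion absorbing the acidic product. DBU-induced enol lactonisation then gives the 4-hydroxy-2-pyrone, and the labile stereocentre of 13 disappears.

Step 9
Reactants: 14 5-[2-(benzyloxy)benzyl]-4-hydroxy-6-[2-Ar(DEF)-ethyl]-2H-pyran-2-one
Product: 17 8-[2-(benzyloxy)benzyl]-7-[2-Ar(DEF)-ethyl]-4H,5H-pyrano[4,3-b]pyran-4,5-dione, via O-acyl pyrone 15 (not isolated), via C-acyl pyrone 16 (not isolated)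
Conditions: (E)-EtOCH=CHCOCl, Et3N, CH2Cl2, 0 °C; DMAP (0.3 equiv), rt; TsOH·H2O (cat.), toluene, 60 °C
Reagents that add atoms: (E)-3-ethoxyacryloyl chloride CCO/C=C/C(=O)Cl
Why: O-acylation and a DMAP-catalysed O-to-C acyl shift (Fries type, standard for 4-hydroxy-2-pyrones), then oxa-Michael addition–elimination as in chromone formation from 2-hydroxyaryl β-alkoxyvinyl ketones. With one hydroxyl and one nucleophilic carbon in 14, O1 and C4a are fixed by connectivity.

Step 10
Reactants: 17 8-[2-(benzyloxy)benzyl]-7-[2-Ar(DEF)-ethyl]-4H,5H-pyrano[4,3-b]pyran-4,5-dione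
Product: 19 8-[2-(benzyloxy)benzyl]-5,7-dihydroxy-6-[Ar(DEF)-methyl]-4H-chromen-4-one, via acylketene enol 18 (not isolated)
Conditions: 17 added to KN(SiMe3)2 (2.2 equiv), THF (0.01 M), −78 °C, then to 50 °C; aq. HCl
Reagents that add atoms: none
Why: Proposed new method: The amide base removes a proton from the C6 methylene of 17, the site at which 6-alkyl-2-pyrones are routinely metalated and which here is vinylogously acidified by both C4=O and C5=O. The delocalised anion has carbanion character at C4a, so the enol-ester bond C5–O6 can break in an E1cB sense to the acylketene enolate 18, in which O6 has become the C7 enolate oxygen and the C8=C8a geometry inherited from the ring holds C6 next to C5. Closure through oxygen only returns the anion of 17, whereas closure through carbon, a 6π electrocyclisation of the C6=C7–C8=C8a–C4a=C5 triene that forms the C5–C6 bond and the six-membered carbocycle, gives a cyclohexadienone that tautomerises irreversibly to the bis-phenoxide of 19, so the equilibrium should drain into ring A. The closest known reaction types are the alkoxide-induced conversion of 4-alkoxy-6-methyl-2-pyrones into phloroglucinol ethers, the Dieckmann closure of 2-(2-oxoalkyl)benzoates to naphthalene-1,3-diols, and the dienylketene electrocyclisation that ends cyclobutenone benzannulations. A non-nucleophilic base is required because an alkoxide would add at C2 and expel O1 as an inert pyronate, which would also put the O1/5-OH distinction at risk. No stereocentre is formed and no regiochemical choice exists: O1 never leaves C8a, the ring C arm is already on C8, and the ring D arm travels with C6. The selectivity needed is C6–H deprotonation over the merely benzylic methylenes, secured by a wide acidity gap, and unimolecular reaction over Michael addition of the anion to C2 of neutral 17, secured by inverse addition to excess base at high dilution.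

Step 11
Reactants: 19 8-[2-(benzyloxy)benzyl]-5,7-dihydroxy-6-[Ar(DEF)-methyl]-4H-chromen-4-one
Product: 20 5,7-bis(benzyloxy)-8-[2-(benzyloxy)benzyl]-6-[Ar(DEF)-methyl]-4H-chromen-4-one
Conditions: BnBr, K2CO3, Bu4NI (cat.), DMF, 60 °C
Reagents that add atoms: benzyl bromide BrCc1ccccc1
Why: Williamson etherification. The chromone is stable to carbonate, ring A has no free carbon left for C-alkylation, and masking 5-OH locks the constitution of the flavanone formed next.

Step 12
Reactants: 20 5,7-bis(benzyloxy)-8-[2-(benzyloxy)benzyl]-6-[Ar(DEF)-methyl]-4H-chromen-4-one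
Product: 21 (2S)-5,7-bis(benzyloxy)-8-[2-(benzyloxy)benzyl]-6-[Ar(DEF)-methyl]-2-phenylchroman-4-one
Conditions: PhB(OH)2 (3 equiv), [Rh(OH)(cod)]2 (2.5 mol %), (S)-MeO-F12-BIPHEP (5.5 mol %), CH2Cl2/H2O, 20 °C
Reagents that add atoms: phenylboronic acid OB(O)c1ccccc1
Why: Hayashi–Miyaura 1,4-addition of an arylboronic acid to a chromone, a reaction type known for 5,7-dioxygenated chromones. Phenylrhodium inserts into C2=C3, water protonates the enolate, and the chiral diphosphine alone sets C2. The neutral medium avoids retro-oxa-Michael opening, and CH2Cl2 restrains a second 1,2-addition.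

Step 13
Reactants: 21 (2S)-5,7-bis(benzyloxy)-8-[2-(benzyloxy)benzyl]-6-[Ar(DEF)-methyl]-2-phenylchroman-4-one
Product: 22 (2S)-5,7-dihydroxy-8-(2-hydroxybenzyl)-6-{2-hydroxy-5-[2-hydroxy-3-(2-hydroxybenzyl)benzyl]benzyl}-2-phenylchroman-4-one (target)
Conditions: H2 (1 atm), Pd/C (10 %), EtOAc/MeOH, rt
Reagents that add atoms: none
Why: Neutral hydrogenolysis of six aryl benzyl ethers, routine for benzyl-protected flavanones. No acid or base is present, so C2 and the C6/C8 assignment should be untouched.

## Compound list

1 | methyl acetoacetate | CC(=O)CC(=O)OC | starting material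
2 | 1-(benzyloxy)-2-(bromomethyl)benzene | BrCc1ccccc1OCc1ccccc1 | starting material
3 | methyl 5-[2-(benzyloxy)phenyl]-3-oxopentanoate | COC(=O)CC(=O)CCc1ccccc1OCc1ccccc1 | intermediate
4 | 3,4-dihydrocoumarin | O=C1CCc2ccccc2O1 | starting material
5 | methyl 3-[2-(benzyloxy)phenyl]propanoate | COC(=O)CCc1ccccc1OCc1ccccc1 | intermediate
6 | methyl 3-[2-(benzyloxy)-5-formylphenyl]propanoate | COC(=O)CCc1cc(C=O)ccc1OCc1ccccc1 | intermediate
7 | cyclohexanone | O=C1CCCCC1 | starting material
8 | 2-(benzyloxy)benzaldehyde | O=Cc1ccccc1OCc1ccccc1 | starting material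
9 | (E)-2-[2-(benzyloxy)benzylidene]cyclohexan-1-one | O=C1CCCC/C1=C\c1ccccc1OCc1ccccc1 | intermediate
10 | unsymmetrical (E,E)-2,6-bis(arylidene)cyclohexanone | O=C1/C(CCC/C1=C\c1ccccc1OCc1ccccc1)=C/c1ccc(OCc2ccccc2)c(CCC(=O)OC)c1 | intermediate
11 | methyl 3-[2-(benzyloxy)-5-({3-[2-(benzyloxy)benzyl]-2-hydroxyphenyl}methyl)phenyl]propanoate | COC(=O)CCc1cc(Cc2cccc(Cc3ccccc3OCc3ccccc3)c2O)ccc1OCc1ccccc1 | intermediate
12 | methyl 3-Ar(DEF)-propanoate | COC(=O)CCc1cc(Cc2cccc(Cc3ccccc3OCc3ccccc3)c2OCc2ccccc2)ccc1OCc1ccccc1 | intermediate
13 | methyl 4-[2-(benzyloxy)benzyl]-3,5-dioxo-7-Ar(DEF)-heptanoate (C4 configurationally labile) | COC(=O)CC(=O)C(Cc1ccccc1OCc1ccccc1)C(=O)CCc1cc(Cc2cccc(Cc3ccccc3OCc3ccccc3)c2OCc2ccccc2)ccc1OCc1ccccc1 | intermediate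
14 | 5-[2-(benzyloxy)benzyl]-4-hydroxy-6-[2-Ar(DEF)-ethyl]-2H-pyran-2-one | O=C1C=C(O)C(Cc2ccccc2OCc2ccccc2)=C(CCc2cc(Cc3cccc(Cc4ccccc4OCc4ccccc4)c3OCc3ccccc3)ccc2OCc2ccccc2)O1 | intermediate
15 | 4-O-[(E)-3-ethoxyacryloyl] ester of 14 | O=C1C=C(OC(=O)/C=C/OCC)C(Cc2ccccc2OCc2ccccc2)=C(CCc2cc(Cc3cccc(Cc4ccccc4OCc4ccccc4)c3OCc3ccccc3)ccc2OCc2ccccc2)O1 | intermediate
16 | 3-[(E)-3-ethoxyacryloyl] derivative of 14 | CCO/C=C/C(=O)C1=C(O)C(Cc2ccccc2OCc2ccccc2)=C(CCc2cc(Cc3cccc(Cc4ccccc4OCc4ccccc4)c3OCc3ccccc3)ccc2OCc2ccccc2)OC1=O | intermediate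
17 | 8-[2-(benzyloxy)benzyl]-7-[2-Ar(DEF)-ethyl]-4H,5H-pyrano[4,3-b]pyran-4,5-dione | O=C1C=COC2=C1C(=O)OC(CCc3cc(Cc4cccc(Cc5ccccc5OCc5ccccc5)c4OCc4ccccc4)ccc3OCc3ccccc3)=C2Cc1ccccc1OCc1ccccc1 | intermediate
18 | ring-opened acylketene, drawn as the neutral C7 enol (present as its potassium enolate) | O=C=C1C(=O)C=COC1=C(Cc2ccccc2OCc2ccccc2)C(O)=CCc2cc(Cc3cccc(Cc4ccccc4OCc4ccccc4)c3OCc3ccccc3)ccc2OCc2ccccc2 | intermediate
19 | 8-[2-(benzyloxy)benzyl]-5,7-dihydroxy-6-[Ar(DEF)-methyl]-4H-chromen-4-one | O=c1ccoc2c(Cc3ccccc3OCc3ccccc3)c(O)c(Cc3cc(Cc4cccc(Cc5ccccc5OCc5ccccc5)c4OCc4ccccc4)ccc3OCc3ccccc3)c(O)c12 | intermediate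
20 | 5,7-bis(benzyloxy)-8-[2-(benzyloxy)benzyl]-6-[Ar(DEF)-methyl]-4H-chromen-4-one | O=c1ccoc2c(Cc3ccccc3OCc3ccccc3)c(OCc3ccccc3)c(Cc3cc(Cc4cccc(Cc5ccccc5OCc5ccccc5)c4OCc4ccccc4)ccc3OCc3ccccc3)c(OCc3ccccc3)c12 | intermediate
21 | (2S)-5,7-bis(benzyloxy)-8-[2-(benzyloxy)benzyl]-6-[Ar(DEF)-methyl]-2-phenylchroman-4-one | O=C1C[C@@H](c2ccccc2)Oc2c(Cc3ccccc3OCc3ccccc3)c(OCc3ccccc3)c(Cc3cc(Cc4cccc(Cc5ccccc5OCc5ccccc5)c4OCc4ccccc4)ccc3OCc3ccccc3)c(OCc3ccccc3)c21 | intermediate
22 | (2S)-5,7-dihydroxy-8-(2-hydroxybenzyl)-6-{2-hydroxy-5-[2-hydroxy-3-(2-hydroxybenzyl)benzyl]benzyl}-2-phenylchroman-4-one | O=C1C[C@@H](c2ccccc2)Oc2c(Cc3ccccc3O)c(O)c(Cc3cc(Cc4cccc(Cc5ccccc5O)c4O)ccc3O)c(O)c21 | target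

## Step count and least certain steps

Total: 13 steps. Longest linear sequence: 11 steps (2, 3, 5, 6, 7, 8, 9, 10, 11, 12, 13).

**Step 10 (key step, new method).**
- *Most likely failure:* the strongly stabilised anion of 17 persists without breaking the C5–O6 bond. Alternatively, at the temperature needed for opening, the acylketene or the anion is consumed by intermolecular addition to C2 of another molecule.
- *Fallback (known chemistry):* it sets out from 13, which is isolated by the cold acidic work-up of step 8 without the DBU treatment. C-acylation of its magnesium enolate at C4a (MgCl2, pyridine, the acid chloride of step 9) and acid-induced closure give methyl 2-{1-[2-(benzyloxy)phenyl]-3-oxo-5-Ar(DEF)-pentan-2-yl}-4-oxo-4H-pyran-3-carboxylate F1. LiN(iPr)2 (3 equiv) then forms the C8,C6-dianion. Its terminal carbanion closes on the C5 ester in a Dieckmann condensation, as in the classical closure of 2-(2-oxoalkyl)benzoates to naphthalene-1,3-diols. The route is rejoined at 19.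

**Step 9.**
- *Most likely failure:* the O-to-C acyl shift is slow because the β-ethoxyacryloyl group is a poor acyl donor, and DMAP or chloride adds at its β-carbon, so material is lost to oligomerisation.
- *Fallback:* from 14, the heterocycle is built from a two-carbon and a one-carbon unit instead. Acetylation at C4a (AcOH, dicyclohexylcarbodiimide, DMAP) gives the 3-acetyl-4-hydroxy-2-pyrone F2. Condensation with dimethylformamide dimethyl acetal gives the enaminone F3. Acid then closes F3 with loss of the amine, and the route is rejoined at 17.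

**Step 8.**
- *Most likely failure:* proton transfer from the enolisable ester 12 to the dianion, and sluggish attack of a secondary carbanion on an unactivated ester, so conversion is low.
- *Fallback:* the Claisen union is replaced by aldol addition and oxidation. From 12, iBu2AlH at −78 °C gives 3-Ar(DEF)-propanal F4. The dianion of 3 adds to it to give the δ-hydroxy-β-keto ester F5 as a mixture of diastereomers. Dess–Martin periodinane returns the route at 13, which is lactonised as before.

**Step 12.**
- *Most likely failure:* low reactivity of the electron-rich, peri-substituted chromone so that protodeboronation wins, insufficient facial selectivity, or a following 1,2-addition.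
- *Fallback:* a dynamic resolution that turns the lability of C2 into an asset. From 20, copper-catalysed addition of PhMgBr (CuBr·SMe2, Me3SiCl, THF, −78 °C) gives the racemic flavanone F6. Transfer hydrogenation with RuCl(p-cymene)[(S,S)-TsDPEN] and HCO2H/DBU is then run under conditions where base-induced retro-oxa-Michael and oxa-Michael steps racemise C2. The 5-O-benzyl group leaves O1 as the only oxygen that can re-close. This should funnel both enantiomers into the cis alcohol, the (2S,4S)-flavan-4-ol F7. Dess–Martin oxidation rejoins the route at 21.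

## Further compounds

F1 | step 10 | methyl 2-{1-[2-(benzyloxy)phenyl]-3-oxo-5-Ar(DEF)-pentan-2-yl}-4-oxo-4H-pyran-3-carboxylate | COC(=O)C1=C(C(Cc2ccccc2OCc2ccccc2)C(=O)CCc2cc(Cc3cccc(Cc4ccccc4OCc4ccccc4)c3OCc3ccccc3)ccc2OCc2ccccc2)OC=CC1=O
F2 | step 9 | 3-acetyl-5-[2-(benzyloxy)benzyl]-4-hydroxy-6-[2-Ar(DEF)-ethyl]-2H-pyran-2-one | CC(=O)C1=C(O)C(Cc2ccccc2OCc2ccccc2)=C(CCc2cc(Cc3cccc(Cc4ccccc4OCc4ccccc4)c3OCc3ccccc3)ccc2OCc2ccccc2)OC1=O
F3 | step 9 | 5-[2-(benzyloxy)benzyl]-3-[(E)-3-(dimethylamino)acryloyl]-4-hydroxy-6-[2-Ar(DEF)-ethyl]-2H-pyran-2-one | CN(C)/C=C/C(=O)C1=C(O)C(Cc2ccccc2OCc2ccccc2)=C(CCc2cc(Cc3cccc(Cc4ccccc4OCc4ccccc4)c3OCc3ccccc3)ccc2OCc2ccccc2)OC1=O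
F4 | step 8 | 3-Ar(DEF)-propanal | O=CCCc1cc(Cc2cccc(Cc3ccccc3OCc3ccccc3)c2OCc2ccccc2)ccc1OCc1ccccc1
F5 | step 8 | methyl 4-[2-(benzyloxy)benzyl]-5-hydroxy-3-oxo-7-Ar(DEF)-heptanoate (diastereomer mixture) | COC(=O)CC(=O)C(Cc1ccccc1OCc1ccccc1)C(O)CCc1cc(Cc2cccc(Cc3ccccc3OCc3ccccc3)c2OCc2ccccc2)ccc1OCc1ccccc1
F6 | step 12 | racemic 5,7-bis(benzyloxy)-8-[2-(benzyloxy)benzyl]-6-[Ar(DEF)-methyl]-2-phenylchroman-4-one | O=C1CC(c2ccccc2)Oc2c(Cc3ccccc3OCc3ccccc3)c(OCc3ccccc3)c(Cc3cc(Cc4cccc(Cc5ccccc5OCc5ccccc5)c4OCc4ccccc4)ccc3OCc3ccccc3)c(OCc3ccccc3)c21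
F7 | step 12 | (2S,4S)-5,7-bis(benzyloxy)-8-[2-(benzyloxy)benzyl]-6-[Ar(DEF)-methyl]-2-phenylchroman-4-ol | O[C@H]1C[C@@H](c2ccccc2)Oc2c(Cc3ccccc3OCc3ccccc3)c(OCc3ccccc3)c(Cc3cc(Cc4cccc(Cc5ccccc5OCc5ccccc5)c4OCc4ccccc4)ccc3OCc3ccccc3)c(OCc3ccccc3)c21
A1 | alternative 1 | (S)-pinocembrin | O=C1C[C@@H](c2ccccc2)Oc2cc(O)cc(O)c21
A2 | alternative 1 | 2-(hydroxymethyl)-4-[2-hydroxy-3-(2-hydroxybenzyl)benzyl]phenol | OCc1cc(Cc2cccc(Cc3ccccc3O)c2O)ccc1O
A3 | alternative 1 | (2S)-5,7-dihydroxy-8-(2-hydroxybenzyl)-2-phenylchroman-4-one | O=C1C[C@@H](c2ccccc2)Oc2c(Cc3ccccc3O)c(O)cc(O)c21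
A4 | alternative 1 | (2S)-5,7-dihydroxy-6-(2-hydroxybenzyl)-2-phenylchroman-4-one | O=C1C[C@@H](c2ccccc2)Oc2cc(O)c(Cc3ccccc3O)c(O)c21
A5 | alternative 2 | fully armed (E)-2',4',6'-trihydroxychalcone | O=C(/C=C/c1ccccc1)c1c(O)c(Cc2ccccc2O)c(O)c(Cc2cc(Cc3cccc(Cc4ccccc4O)c3O)ccc2O)c1O
A6 | alternative 3 | 5,7-bis(benzyloxy)-8-[2-(benzyloxy)benzyl]-6-iodo-4H-chromen-4-one | O=c1ccoc2c(Cc3ccccc3OCc3ccccc3)c(OCc3ccccc3)c(I)c(OCc3ccccc3)c12
A7 | alternative 3 | [Ar(DEF)-methyl]zinc chloride | Cl[Zn]Cc1cc(Cc2cccc(Cc3ccccc3OCc3ccccc3)c2OCc2ccccc2)ccc1OCc1ccccc1
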